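**Retrosynthetic overview**
1. Target 14 ⇐ acylation of the cis-hydroxy ether 13 ⇐ diastereoselective reduction of the β,γ-unsaturated ketone 12.
2. 12 ⇐ the bond between the ring CH and the exocyclic OCH2 carbon, made by anti-SE2' aryloxymethylation of the cyclic allylsilane 8 with 7-(chloromethoxy)coumarin 11 (two steps from umbelliferone).
3. 8 ⇐ catalytic enantioselective conjugate silylation of the linear dienone 6 ⇐ 4-methylanisole (Birch dearomatisation, gem-dimethylation, dehydrogenation).
4. Rings: none is constructed; the cyclohexene is the dearomatised benzene ring of 4-methylanisole and the coumarin bicycle enters intact.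
5. Enabling feature: in the cyclohexene ring the CH bearing CH2OAr is the γ-terminus of the allyl triad CH–C(CH3)=CH, whose other terminus is β to the oxygen-bearing ring carbon, while the CMe2 carbon isolates that carbonyl from the alkene; a β-silyl ketone is therefore an allylsilane, and SE2' attack at the CH terminus leaves the double bond where the target has it.

Key step: step 7

Assumption: the sense of induction of the chiral NHC–Cu catalyst on dienone 6 is not predicted here; the ligand antipode that gives (R)-8 is meant, to be fixed by correlation on the first run.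

**Step 1**
Reactants: 1 4-methylanisole
Product: 3 4-methylcyclohex-3-en-1-one, via 1-methoxy-4-methylcyclohexa-1,4-diene 2 (not isolated)
Conditions: Li, NH3(l), THF, t-BuOH, −78 → −33 °C; then (CO2H)2 (cat.), MeOH/H2O, rt
Reagents that add atoms: water, O
Why: Birch reduction should give the 2,5-dihydroanisole 2 with both substituents on the remaining double bonds, and mild acid hydrolysis of the enol ether unmasks the β,γ-unsaturated ketone; no stereocentre is formed.

**Step 2**
Reactants: 3 4-methylcyclohex-3-en-1-one
Product: 4 2,2,4-trimethylcyclohex-3-en-1-one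
Conditions: t-BuOK (2.2 equiv), MeI (2.5 equiv), THF, 0 °C → rt
Reagents that add atoms: iodomethane, CI
Why: Deconjugative α,α-dialkylation of an enone: deprotonation at the carbon between carbonyl and alkene gives the extended dienolate, which should be methylated twice at its α-carbon, so the gem-dimethyl group is installed and the alkene stays β,γ.

**Step 3**
Reactants: 4 2,2,4-trimethylcyclohex-3-en-1-one
Product: 6 4,6,6-trimethylcyclohexa-2,4-dien-1-one, via silyl enol ether 5 (not isolated)
Conditions: LDA, THF, −78 °C; TMSCl; then Pd(OAc)2 (1.05 equiv), MeCN, rt; used at once, cold and dilute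
Reagents that add atoms: none
Why: Saegusa–Ito oxidation: the ketone can enolise only towards its CH2 side, and Pd(II) should convert the silyl enol ether into the enone, which is conjugated with the existing alkene to give the linear dienone; the quaternary carbon prevents tautomerisation to a phenol.

**Step 4**
Reactants: 6 4,6,6-trimethylcyclohexa-2,4-dien-1-one
Product: 8 (5R)-5-[dimethyl(phenyl)silyl]-2,2,4-trimethylcyclohex-3-en-1-one, via pinacolboron enolate 7 (not isolated)
Conditions: CuCl (5 mol %), chiral C1-symmetric imidazolinium salt (NHC precursor, 5.5 mol %), NaOt-Bu (11 mol %), PhMe2Si–Bpin (1.1 equiv), THF, −78 °C; then aq. NH4Cl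
Reagents that add atoms: (dimethylphenylsilyl)boronic acid pinacol ester, C[Si](C)(c1ccccc1)B1OC(C)(C)C(C)(C)O1
Why: Copper-catalysed enantioselective conjugate silyl addition: the NHC–Cu–Si species should add 1,4 to the β-carbon (the δ-carbon is neopentyl and shielded by the CMe2 group), the ligand selecting the enone face so that the new C–Si centre is (R), and hydrolysis of the boron enolate gives the ketone with the γ,δ-alkene untouched.

**Step 5**
Reactants: 9 umbelliferone (7-hydroxy-2H-chromen-2-one)
Product: 10 7-[(methylsulfanyl)methoxy]-2H-chromen-2-one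
Conditions: ClCH2SMe (1.2 equiv), K2CO3, NaI (cat.), DMF, rt
Reagents that add atoms: chloromethyl methyl sulfide, CSCCl
Why: Williamson-type O-alkylation of the acidic 7-hydroxyl group by the α-chloro sulfide (iodide catalysis) should give the O,S-acetal; the lactone is stable to carbonate.

**Step 6**
Reactants: 10 7-[(methylsulfanyl)methoxy]-2H-chromen-2-one
Product: 11 7-(chloromethoxy)-2H-chromen-2-one
Conditions: SO2Cl2 (1.05 equiv), CH2Cl2, 0 °C → rt; volatiles removed, used crude
Reagents that add atoms: sulfuryl chloride, O=S(=O)(Cl)Cl
Why: Chlorinolysis of an O,S-acetal: the chlorosulfonium ion should collapse to the aryl chloromethyl ether with loss of methanesulfenyl chloride, the standard route to aryloxymethyl chlorides; the electron-poor coumarin alkene is not expected to react at 0 °C.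

**Step 7**
Reactants: 8 (5R)-5-[dimethyl(phenyl)silyl]-2,2,4-trimethylcyclohex-3-en-1-one; 11 7-(chloromethoxy)-2H-chromen-2-one
Product: 12 7-{[(1S)-2,6,6-trimethyl-5-oxocyclohex-2-en-1-yl]methoxy}-2H-chromen-2-one
Conditions: 11 (1.4 equiv), SnCl4 (2.2 equiv), 2,6-di-tert-butyl-4-methylpyridine (0.3 equiv), CH2Cl2, −78 °C; cold aq. NaHCO3 quench
Reagents that add atoms: none
Why: SnCl4 ionises 11 to the coumarinyloxymethyl oxocarbenium ion, which is attacked by the γ-carbon of the allylsilane (the =CH next to the CMe2 carbon) on the face anti to the C–Si bond; the tertiary β-silyl cation at the methyl-bearing carbon then loses silicon as PhMe2SiCl, so the double bond moves into its final position. The closest known reaction type is the Hosomi–Sakurai reaction of allylsilanes with α-chloro ethers, run here as a stereospecific SE2' process on a cyclic allylsilane. No ring is closed. The new stereocentre (ring CH bearing CH2OAr) is set as (S) by 1,3-chirality transfer from the (R)-C–Si centre under the anti-SE2' rule, the pseudo-axial silyl group shielding its own face. The step needs γ- over α-attack and reaction at the alkene instead of the ketone or the coumarin: the β-silicon effect directs the electrophile to the γ-terminus, the quaternary carbon insulates the ketone from the alkene, and low temperature with a hindered pyridine base should suppress protodesilylation and migration of the new double bond into conjugation.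

**Step 8**
Reactants: 12 7-{[(1S)-2,6,6-trimethyl-5-oxocyclohex-2-en-1-yl]methoxy}-2H-chromen-2-one
Product: 13 7-{[(1S,5R)-5-hydroxy-2,6,6-trimethylcyclohex-2-en-1-yl]methoxy}-2H-chromen-2-one
Conditions: NaBH4 (1.0 equiv), CeCl3·7H2O (1.0 equiv), MeOH/THF, −40 °C
Reagents that add atoms: none
Why: Luche-type 1,2-reduction: hydride should attack the carbonyl face anti to the 1,3-related CH2OAr side chain (axial attack in the half-chair with the side chain pseudo-equatorial), giving the (R)-carbinol cis to the side chain as in the reduction of 4,4-dimethyl-3-keto terpenoids to equatorial alcohols, while the non-basic medium keeps the β,γ-alkene in place and the coumarin intact.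

**Step 9**
Reactants: 13 7-{[(1S,5R)-5-hydroxy-2,6,6-trimethylcyclohex-2-en-1-yl]methoxy}-2H-chromen-2-one
Product: 14 (1R,5S)-4,6,6-trimethyl-5-{[(2-oxo-2H-chromen-7-yl)oxy]methyl}cyclohex-3-en-1-yl 3-methylbutanoate
Conditions: isovaleryl chloride (1.5 equiv), pyridine, DMAP (cat.), CH2Cl2, 0 °C → rt
Reagents that add atoms: 3-methylbutanoyl chloride, CC(C)CC(=O)Cl
Why: DMAP-catalysed acyl transfer to the secondary alcohol should proceed with retention at the carbinol centre, as for equatorial hydroxyl groups next to a gem-dimethyl carbon in terpenoids.

**Compound list**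
1 | 4-methylanisole | COc1ccc(C)cc1 | starting material
2 | 1-methoxy-4-methylcyclohexa-1,4-diene | COC1=CCC(C)=CC1 | intermediate
3 | 4-methylcyclohex-3-en-1-one | O=C1CC=C(C)CC1 | intermediate
4 | 2,2,4-trimethylcyclohex-3-en-1-one | O=C1CCC(C)=CC1(C)C | intermediate
5 | trimethyl[(4,6,6-trimethylcyclohexa-1,4-dien-1-yl)oxy]silane | C[Si](C)(C)OC1=CCC(C)=CC1(C)C | intermediate
6 | 4,6,6-trimethylcyclohexa-2,4-dien-1-one | O=C1C=CC(C)=CC1(C)C | intermediate
7 | 2-{[(3R)-3-[dimethyl(phenyl)silyl]-4,6,6-trimethylcyclohexa-1,4-dien-1-yl]oxy}-4,4,5,5-tetramethyl-1,3,2-dioxaborolane | CC1(C)C=C(C)[C@H]([Si](C)(C)c2ccccc2)C=C1OB1OC(C)(C)C(C)(C)O1 | intermediate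
8 | (5R)-5-[dimethyl(phenyl)silyl]-2,2,4-trimethylcyclohex-3-en-1-one | O=C1C[C@@H]([Si](C)(C)c2ccccc2)C(C)=CC1(C)C | intermediate
9 | umbelliferone (7-hydroxy-2H-chromen-2-one) | O=c1ccc2ccc(O)cc2o1 | starting material
10 | 7-[(methylsulfanyl)methoxy]-2H-chromen-2-one | CSCOc1ccc2ccc(=O)oc2c1 | intermediate
11 | 7-(chloromethoxy)-2H-chromen-2-one | ClCOc1ccc2ccc(=O)oc2c1 | intermediate
12 | 7-{[(1S)-2,6,6-trimethyl-5-oxocyclohex-2-en-1-yl]methoxy}-2H-chromen-2-one | O=C1CC=C(C)[C@H](COc2ccc3ccc(=O)oc3c2)C1(C)C | intermediate
13 | 7-{[(1S,5R)-5-hydroxy-2,6,6-trimethylcyclohex-2-en-1-yl]methoxy}-2H-chromen-2-one | CC1=CC[C@@H](O)C(C)(C)[C@H]1COc1ccc2ccc(=O)oc2c1 | intermediate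
14 | (1R,5S)-4,6,6-trimethyl-5-{[(2-oxo-2H-chromen-7-yl)oxy]methyl}cyclohex-3-en-1-yl 3-methylbutanoate | CC1=CC[C@@H](OC(=O)CC(C)C)C(C)(C)[C@H]1COc1ccc2ccc(=O)oc2c1 | target

**Totals**
Total step count: 9. Longest linear sequence: 7 steps (steps 1, 2, 3, 4, 7, 8, 9, from 4-methylanisole).

**Steps most likely to fail**

Step 7. The ionised chloromethyl ether may be consumed by Friedel–Crafts attack on the alkoxy-activated coumarin ring. Bond formation at the neopentyl γ-terminus may also be slow enough for protodesilylation to win or for the anti selectivity to erode. The fallback sets out from 8 and takes the arene out of the cationic step. An SE2' reaction of 8 with formaldehyde (1,3,5-trioxane, TiCl4, CH2Cl2, −78 °C) should give (3S)-3-(hydroxymethyl)-2,2,4-trimethylcyclohex-4-en-1-one F1 with the same anti chirality transfer. A Mitsunobu etherification of F1 with umbelliferone 9 (PPh3, DIAD, THF) then returns to the route at 12.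

Step 4. Silyl transfer may compete at the δ-carbon (1,6-addition), the catalyst may discriminate the enone faces poorly on this γ-substituted linear dienone, and the dienone may dimerise by Diels–Alder reaction before it is consumed. The fallback sets out from 6 and replaces silicon by boron, for which a wider range of ligands is established. Copper-catalysed enantioselective conjugate borylation (CuCl, chiral bisphosphine, NaOt-Bu, B2pin2, MeOH, THF) would give (5S)-2,2,4-trimethyl-5-(4,4,5,5-tetramethyl-1,3,2-dioxaborolan-2-yl)cyclohex-3-en-1-one F2, with boron on the face opposite to that used for silicon. Allylboration of formaldehyde through the closed six-membered transition state (syn-SE2'; paraformaldehyde, toluene, warm) would give the borate ester 2-{[(1S)-2,6,6-trimethyl-5-oxocyclohex-2-en-1-yl]methoxy}-4,4,5,5-tetramethyl-1,3,2-dioxaborolane F3. Work-up hydrolyses it to (3S)-3-(hydroxymethyl)-2,2,4-trimethylcyclohex-4-en-1-one F1, and the Mitsunobu etherification with 9 returns to the route at 12.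

Step 8. Facial selectivity of hydride delivery may be poor, since both carbonyl faces are flanked by a methyl group. The β,γ-double bond may also migrate into conjugation and be followed by 1,4-reduction. The fallback sets out from 12 and returns at 13, replacing substrate control by reagent control. A Corey–Bakshi–Shibata reduction ((S)-Me-CBS oxazaborolidine, catecholborane, toluene, −40 °C) differentiates the CMe2 and CH2 flanks of the carbonyl and should deliver the (R)-carbinol under non-basic conditions, matched with the substrate bias. No new compound is made.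

**Further compounds**
F1 | step 7 | (3S)-3-(hydroxymethyl)-2,2,4-trimethylcyclohex-4-en-1-one | O=C1CC=C(C)[C@H](CO)C1(C)C
F2 | step 4 | (5S)-2,2,4-trimethyl-5-(4,4,5,5-tetramethyl-1,3,2-dioxaborolan-2-yl)cyclohex-3-en-1-one | O=C1C[C@H](B2OC(C)(C)C(C)(C)O2)C(C)=CC1(C)C
F3 | step 4 | 2-{[(1S)-2,6,6-trimethyl-5-oxocyclohex-2-en-1-yl]methoxy}-4,4,5,5-tetramethyl-1,3,2-dioxaborolane | O=C1CC=C(C)[C@H](COB2OC(C)(C)C(C)(C)O2)C1(C)C
F0 | step 8 | none | none
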